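Retrosynthetic overview
1. The strategy rests on the end of the C9 side chain of ring B. This is the (13E)-C13=C14 enoic acid, in which the C16 methyl and the C15 carboxyl are cis. Both carbons are added syn to a terminal C13≡C14 alkyne (bonds C13–C16 and C14–C15) by methylalumination and carboxylation.
2. After that step only protecting-group work remains: the O3 silyl group comes off, the O3 acetate goes on, and the O19 silyl group comes off.
3. Alkyne 19 comes from the C13 methyl ketone 16 by enol phosphate elimination. The primary O19 and the axial secondary O3 are told apart by silylation.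
4. Ring A (C4–C5) and then ring B (C9–C10) close in one oxidative radical bicyclisation of the (E,E)-dienyl 2-methyl β-keto ester 9. Its 8-phenylmenthyl group sets C4, C5, C9 and C10 in the ent-labdane sense. An 8(17)→7 alkene shift and equatorial hydride attack at C3 follow.
5. Ester 9 is assembled (bond C1–C2) from the allylic bromide of geranylacetone ketal and the dianion of the auxiliary 2-methylacetoacetate.

Key step: step 13

Numbering: labdane numbering is used throughout, and already for the acyclic precursors. In the dinor compounds the side-chain terminus is C14.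
Assumption: the uncomplexed C4 radical is taken to react in the conformer with the ketone and ester C=O dipoles opposed and the ester C=O syn to the carbinol C–H of the auxiliary. The phenyl ring then covers the face that would lead to the normal series. If the sense proved opposite, the commercial (1R,2S,5R) antipode would be used in the same steps.

Step 1
Reactants: 1 (E)-geranylacetone
Product: 2 geranylacetone ethylene ketal, 2-[(3E)-4,8-dimethylnona-3,7-dien-1-yl]-2-methyl-1,3-dioxolane
Conditions: HOCH2CH2OH (3 equiv), PPTS (5 mol %), benzene, Dean–Stark, reflux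
Reagents that add atoms: ethylene glycol, OCCO
Why: Acid-catalysed ketalisation with azeotropic water removal masks the only carbonyl group, which must not meet the dianion of step 5 or the hydrides of steps 8 and 9, and the mild pyridinium acid leaves both trisubstituted alkenes and the E geometry untouched.

Step 2
Reactants: 2 geranylacetone ethylene ketal
Product: 3 (2E,6E)-2,6-dimethyl-9-(2-methyl-1,3-dioxolan-2-yl)nona-2,6-dien-1-ol
Conditions: SeO2 (0.1 equiv), t-BuOOH (2.5 equiv, in decane), salicylic acid (0.1 equiv), CH2Cl2, 0 → 23 °C; then NaBH4, MeOH, 0 °C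
Reagents that add atoms: tert-butyl hydroperoxide, CC(C)(C)OO (oxygen source, relayed by selenium dioxide, O=[Se]=O)
Why: Catalytic SeO2 allylic oxidation (ene reaction, then [2,3]-sigmatropic shift) attacks the more accessible terminal isopropylidene unit and oxidises its E-methyl group, so the new carbinol carbon (C1) lies trans to the chain as the later trans ring fusion requires; NaBH4 returns any over-oxidised enal to 3.

Step 3
Reactants: 3 allylic alcohol
Product: 4 2-[(3E,7E)-9-bromo-4,8-dimethylnona-3,7-dien-1-yl]-2-methyl-1,3-dioxolane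
Conditions: CBr4 (1.2 equiv), PPh3 (1.25 equiv), 2,6-lutidine (0.2 equiv), CH2Cl2, −20 → 0 °C
Reagents that add atoms: carbon tetrabromide, BrC(Br)(Br)Br
Why: The Appel reaction converts the primary allylic alcohol into the bromide by SN2 displacement of the oxyphosphonium ion under neutral conditions, without allylic transposition, loss of alkene geometry or harm to the ketal.

Step 4
Reactants: 5 methyl 2-methyl-3-oxobutanoate (methyl 2-methylacetoacetate); 6 (1S,2R,5S)-8-phenylmenthol
Product: 7 (1S,2R,5S)-8-phenylmenthyl 2-methyl-3-oxobutanoate (epimers at the α-carbon)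
Conditions: 5 (3 equiv), DMAP (0.3 equiv), toluene, reflux through 4 Å molecular sieves
Reagents that add atoms: none
Why: DMAP-catalysed transesterification of an enolisable β-keto ester (through the acylketene) accepts hindered secondary alcohols, is driven by removal of methanol and does not touch the three stereocentres of the auxiliary.

Step 5
Reactants: 7 auxiliary 2-methylacetoacetate; 4 allylic bromide
Product: 9 (1S,2R,5S)-8-phenylmenthyl (6E,10E)-2,6,10-trimethyl-13-(2-methyl-1,3-dioxolan-2-yl)-3-oxotrideca-6,10-dienoate (C4 epimers), via dilithium dianion 8 (not isolated)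
Conditions: LDA (2.1 equiv), THF, −78 → 0 °C; 4, 0 °C; AcOH quench
Reagents that add atoms: none
Why: Weiler dianion alkylation: the more basic terminal carbanion of 8 displaces the allylic bromide by SN2 and forms C1–C2 while the stabilised α-position stays an enolate, and the configuration of the C4 methine regenerated on quench is irrelevant because it becomes a planar radical in step 6.

Step 6
Reactants: 9 dienyl β-keto ester
Product: 10 (1S,2R,5S)-8-phenylmenthyl ent-13,13-ethylenedioxy-3-oxo-15,16-dinorlabd-8(17)-en-19-oate. It is a trans-decalin with the C19 ester axial on C4 and on the same face as C20, C18 equatorial, the C9 side chain equatorial, and H5 and H9 on the face opposite C20.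
Conditions: Mn(OAc)3·2H2O (2.2 equiv), Cu(OAc)2·H2O (1 equiv), KOAc (3 equiv), degassed AcOH, 23 °C
Reagents that add atoms: none
Why: Oxidative free-radical polyene cyclisation: Mn(OAc)3 oxidises the enol of 9 to the electrophilic C4 radical, which closes ring A (C4–C5, 6-endo) and then ring B (C10–C9, 6-endo) through a chair–chair array of the two E alkenes, so that C20 and H5 are trans, C11 is equatorial and the ester is axial on C4, while the phenyl ring of the auxiliary screens one face of the radical and so fixes the absolute sense, Cu(OAc)2 oxidises the tertiary C8 radical to the 8(17)-alkene, and the acetate buffer protects the ketal.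

Step 7
Reactants: 10 8(17)-ene keto ester
Product: 11 (1S,2R,5S)-8-phenylmenthyl ent-13,13-ethylenedioxy-3-oxo-15,16-dinorlabd-7-en-19-oate
Conditions: Co(salen)Cl (5 mol %; salen = N,N'-bis(3,5-di-tert-butylsalicylidene)cyclohexane-1,2-diaminate), PhSiH3 (10 mol %), benzene, 23 °C
Reagents that add atoms: none
Why: Cobalt-hydride hydrogen-atom-transfer alkene isomerisation: reversible H-atom addition to C17 gives the tertiary C8 radical, from which the cobalt complex takes back the accessible axial C7–H rather than the shielded tertiary C9–H, and the trisubstituted 7-ene is a much poorer H-atom acceptor than the 1,1-disubstituted alkene, so it should accumulate under neutral conditions that spare ketal, ketone and C9.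

Step 8
Reactants: 11 7-ene keto ester
Product: 12 (1S,2R,5S)-8-phenylmenthyl ent-13,13-ethylenedioxy-3-hydroxy-15,16-dinorlabd-7-en-19-oate, with the 3-OH axial and on the face opposite C19 and C20
Conditions: Li(s-Bu)3BH (L-Selectride, 1.5 equiv), THF, −78 → −20 °C; H2O
Reagents that add atoms: none
Why: Reduction of a cyclohexanone with a bulky trialkylborohydride: Li(s-Bu)3BH avoids the axial trajectory past the axial hydrogens on C1 and C5 and attacks C3 equatorially, which places the new C3–OH axial and anti to C19, while the hindered ester, the ketal and the alkene are inert.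

Step 9
Reactants: 12 axial hydroxy ester
Product: 14 ent-3,19-dihydroxy-15,16-dinorlabd-7-en-13-one (3-OH axial; C19 axial CH2OH), via ketal diol 13 (not isolated)
Conditions: LiAlH4 (4 equiv), THF, 0 °C → reflux; then 1 M aq. HCl–THF, 23 °C
Reagents that add atoms: water, O
Why: LiAlH4 reduction of the neopentyl ester gives the primary C19 alcohol and releases the auxiliary for recovery without touching any stereocentre, and the acidic work-up hydrolyses the dioxolane at a stage where no acid-labile silyl ether is yet present.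

Step 10
Reactants: 14 keto diol
Product: 15 ent-19-(tert-butyldiphenylsilyloxy)-3-hydroxy-15,16-dinorlabd-7-en-13-one
Conditions: TBDPSCl (1.1 equiv), imidazole (2.5 equiv), DMF, 0 → 23 °C
Reagents that add atoms: tert-butyldiphenylsilyl chloride, CC(C)(C)[Si](Cl)(c1ccccc1)c1ccccc1
Why: Chemoselective silylation: the bulky chlorosilane reacts with the primary C19 alcohol much faster than with the axial secondary C3 alcohol next to the quaternary C4.

Step 11
Reactants: 15 C19 silyl ether
Product: 16 ent-19-(tert-butyldiphenylsilyloxy)-3-(triethylsilyloxy)-15,16-dinorlabd-7-en-13-one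
Conditions: TESOTf (1.2 equiv), 2,6-lutidine (2 equiv), CH2Cl2, −78 → −20 °C
Reagents that add atoms: triethylsilyl triflate, CC[Si](CC)(CC)OS(=O)(=O)C(F)(F)F
Why: Silylation with a silyl triflate and a hindered pyridine base overcomes the crowding at the axial C3–OH, and at low temperature the methyl ketone should not be converted into its enol silane.

Step 12
Reactants: 16 bis-silylated methyl ketone
Product: 19 ent-19-(tert-butyldiphenylsilyloxy)-3-(triethylsilyloxy)-15,16-dinorlabd-7-en-13-yne, via enol phosphate 17 (not isolated), via lithium acetylide 18 (not isolated)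
Conditions: LDA (1.1 equiv), THF, −78 °C; ClP(O)(OEt)2 (1.15 equiv), −78 → 23 °C; LDA (2.4 equiv), −78 → 23 °C; H2O
Reagents that add atoms: none
Why: Negishi conversion of a methyl ketone into a terminal alkyne: kinetic deprotonation at the methyl group (C14), O-phosphorylation and LDA-induced β-elimination of diethyl phosphate give the C13≡C14 acetylide, which is protonated on quench, and both silyl ethers and the remote stereocentres are inert to LDA.

Step 13
Reactants: 19 terminal alkyne; 20 trimethylaluminium; 21 carbon dioxide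
Product: 24 ent-(13E)-19-(tert-butyldiphenylsilyloxy)-3-(triethylsilyloxy)labda-7,13-dien-15-oic acid, via alkenylalane 22 (not isolated), via lithium alanate 23 (not isolated)
Conditions: Me3Al (3 equiv), Cp2ZrCl2 (0.3 equiv), CH2Cl2, 0 → 23 °C; volatiles removed in vacuo, hexane–THF; n-BuLi (1.1 equiv), −78 → 0 °C; CO2 (dry gas), −78 → 0 °C; cold 0.5 M aq. HCl
Reagents that add atoms: trimethylaluminium (20), C[Al](C)C; carbon dioxide (21), O=C=O
Why: Me3Al and Cp2ZrCl2 exchange methyl for chloride to give a Lewis-acid-activated methylzirconocene, which adds across C13≡C14 through a four-centre syn transition state with methyl on the substituted carbon C13 and the metal on the terminal carbon C14, and zirconium-to-aluminium exchange releases alkenylalane 22 and the catalyst. n-BuLi turns the weakly nucleophilic alane into alanate 23, whose sp2 C14–Al bond is carboxylated by CO2 with retention, so that C13–C16 and C14–C15 are both made in one flask. This is the Negishi zirconium-catalysed carboalumination with electrophilic trapping of the alkenyl metal, which is well established for terminal alkyl-substituted alkynes. No ring is closed and no stereocentre is created; the only stereo-element formed is the C13=C14 geometry, fixed as E (C16 cis to C15) by syn addition followed by retentive trapping. The step needs regioselectivity (methyl internal), which the free terminal C–H and the unbranched C11–C12 tether secure, and chemoselectivity, which holds because the trisubstituted C7=C8 alkene is not carbometalated and both oxygens are silyl ethers without acidic hydrogen or carbonyl groups. The cold, brief acidic work-up should keep the hindered axial C3 silyl ether in place, and its partial loss would be harmless because step 14 removes it.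

Step 14
Reactants: 24 bis-silylated acid
Product: 25 ent-(13E)-19-(tert-butyldiphenylsilyloxy)-3-hydroxylabda-7,13-dien-15-oic acid
Conditions: AcOH–THF–H2O (3:1:1), 35 °C
Reagents that add atoms: none
Why: Acid-catalysed solvolysis distinguishes the two silyl ethers by orders of magnitude in rate, so the triethylsilyl group leaves while the tert-butyldiphenylsilyl ether, the 7-ene and the enoic acid persist.

Step 15
Reactants: 25 hydroxy acid
Product: 27 ent-(13E)-3-acetoxy-19-(tert-butyldiphenylsilyloxy)labda-7,13-dien-15-oic acid, via mixed anhydride 26 (not isolated)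
Conditions: Ac2O (5 equiv), DMAP (0.2 equiv), pyridine, 23 → 40 °C; then H2O, 23 °C
Reagents that add atoms: acetic anhydride, CC(=O)OC(C)=O
Why: DMAP-catalysed acylation (nucleophilic catalysis) acetylates the hindered axial C3–OH with retention at C3, and the mixed anhydride 26 formed at C15 at the same time is hydrolysed back to the acid when water is added to the pyridine solution.

Step 16
Reactants: 27 acetoxy silyl ether
Product: 28 target, (2E)-5-[(1R,4aS,5R,6S,8aS)-6-acetoxy-5-(hydroxymethyl)-2,5,8a-trimethyl-1,4,4a,5,6,7,8,8a-octahydronaphthalen-1-yl]-3-methylpent-2-enoic acid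
Conditions: HF·pyridine, pyridine–THF, 0 → 23 °C, polypropylene vessel
Reagents that add atoms: none
Why: Fluoride-driven desilylation in a buffered acidic medium frees the C19 alcohol without touching acetate, acid or alkenes, and acetyl migration from O3 to O19 is excluded because the C3–O and C4–C19 bonds are antiperiplanar (trans-diaxial) and cannot reach a cyclic orthoester.

Compound list
1 | (E)-geranylacetone | CC(C)=CCC/C(C)=C/CCC(C)=O | starting material
2 | geranylacetone ethylene ketal | CC(C)=CCC/C(C)=C/CCC1(C)OCCO1 | intermediate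
3 | (2E,6E)-2,6-dimethyl-9-(2-methyl-1,3-dioxolan-2-yl)nona-2,6-dien-1-ol | OC/C(C)=C/CC/C(C)=C/CCC1(C)OCCO1 | intermediate
4 | 2-[(3E,7E)-9-bromo-4,8-dimethylnona-3,7-dien-1-yl]-2-methyl-1,3-dioxolane | BrC/C(C)=C/CC/C(C)=C/CCC1(C)OCCO1 | intermediate
5 | methyl 2-methyl-3-oxobutanoate | COC(=O)C(C)C(C)=O | starting material
6 | (1S,2R,5S)-8-phenylmenthol | C[C@H]1CC[C@@H]([C@H](C1)O)C(C)(C)c1ccccc1 | starting material
7 | (1S,2R,5S)-8-phenylmenthyl 2-methyl-3-oxobutanoate | CC(=O)C(C)C(=O)O[C@H]1C[C@@H](C)CC[C@@H]1C(C)(C)c1ccccc1 | intermediate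
8 | dilithium dianion of 7 | [Li+].[Li+].C=C([O-])C(C)=C([O-])O[C@H]1C[C@@H](C)CC[C@@H]1C(C)(C)c1ccccc1 | intermediate
9 | 8-phenylmenthyl (6E,10E)-2,6,10-trimethyl-13-(2-methyl-1,3-dioxolan-2-yl)-3-oxotrideca-6,10-dienoate | CC(C(=O)CC/C(C)=C/CC/C(C)=C/CCC1(C)OCCO1)C(=O)O[C@H]1C[C@@H](C)CC[C@@H]1C(C)(C)c1ccccc1 | intermediate
10 | 8-phenylmenthyl ent-13,13-ethylenedioxy-3-oxo-15,16-dinorlabd-8(17)-en-19-oate | O=C1CC[C@]2(C)[C@H](CCC(=C)[C@H]2CCC2(C)OCCO2)[C@]1(C)C(=O)O[C@H]1C[C@@H](C)CC[C@@H]1C(C)(C)c1ccccc1 | intermediate
11 | 8-phenylmenthyl ent-13,13-ethylenedioxy-3-oxo-15,16-dinorlabd-7-en-19-oate | O=C1CC[C@]2(C)[C@H](CC=C(C)[C@H]2CCC2(C)OCCO2)[C@]1(C)C(=O)O[C@H]1C[C@@H](C)CC[C@@H]1C(C)(C)c1ccccc1 | intermediate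
12 | 8-phenylmenthyl ent-13,13-ethylenedioxy-3-hydroxy-15,16-dinorlabd-7-en-19-oate (3-OH axial) | O[C@H]1CC[C@]2(C)[C@H](CC=C(C)[C@H]2CCC2(C)OCCO2)[C@]1(C)C(=O)O[C@H]1C[C@@H](C)CC[C@@H]1C(C)(C)c1ccccc1 | intermediate
13 | ent-13,13-ethylenedioxy-15,16-dinorlabd-7-ene-3,19-diol | O[C@H]1CC[C@]2(C)[C@H](CC=C(C)[C@H]2CCC2(C)OCCO2)[C@]1(C)CO | intermediate
14 | ent-3,19-dihydroxy-15,16-dinorlabd-7-en-13-one | O[C@H]1CC[C@]2(C)[C@H](CC=C(C)[C@H]2CCC(C)=O)[C@]1(C)CO | intermediate
15 | 19-O-TBDPS ether of 14 | O[C@H]1CC[C@]2(C)[C@H](CC=C(C)[C@H]2CCC(C)=O)[C@]1(C)CO[Si](c1ccccc1)(c1ccccc1)C(C)(C)C | intermediate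
16 | 3-O-TES, 19-O-TBDPS methyl ketone | CC[Si](CC)(CC)O[C@H]1CC[C@]2(C)[C@H](CC=C(C)[C@H]2CCC(C)=O)[C@]1(C)CO[Si](c1ccccc1)(c1ccccc1)C(C)(C)C | intermediate
17 | C13 diethyl enol phosphate (C13=C14) | CC[Si](CC)(CC)O[C@H]1CC[C@]2(C)[C@H](CC=C(C)[C@H]2CCC(=C)OP(=O)(OCC)OCC)[C@]1(C)CO[Si](c1ccccc1)(c1ccccc1)C(C)(C)C | intermediate
18 | C14 lithium acetylide | CC[Si](CC)(CC)O[C@H]1CC[C@]2(C)[C@H](CC=C(C)[C@H]2CCC#C[Li])[C@]1(C)CO[Si](c1ccccc1)(c1ccccc1)C(C)(C)C | intermediate
19 | 15,16-dinor-7-en-13-yne, 3-O-TES, 19-O-TBDPS | CC[Si](CC)(CC)O[C@H]1CC[C@]2(C)[C@H](CC=C(C)[C@H]2CCC#C)[C@]1(C)CO[Si](c1ccccc1)(c1ccccc1)C(C)(C)C | intermediate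
20 | trimethylaluminium | C[Al](C)C | starting material
21 | carbon dioxide | O=C=O | starting material
22 | (13E)-C14 dimethylalkenylalane | CC[Si](CC)(CC)O[C@H]1CC[C@]2(C)[C@H](CC=C(C)[C@H]2CC/C(C)=C/[Al](C)C)[C@]1(C)CO[Si](c1ccccc1)(c1ccccc1)C(C)(C)C | intermediate
23 | lithium butyl(dimethyl)alkenylalanate | [Li+].CC[Si](CC)(CC)O[C@H]1CC[C@]2(C)[C@H](CC=C(C)[C@H]2CC/C(C)=C/[Al-](C)(C)CCCC)[C@]1(C)CO[Si](c1ccccc1)(c1ccccc1)C(C)(C)C | intermediate
24 | (13E)-7,13-dien-15-oic acid, 3-O-TES, 19-O-TBDPS | CC[Si](CC)(CC)O[C@H]1CC[C@]2(C)[C@H](CC=C(C)[C@H]2CC/C(C)=C/C(=O)O)[C@]1(C)CO[Si](c1ccccc1)(c1ccccc1)C(C)(C)C | intermediate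
25 | (13E)-3-hydroxy acid, 19-O-TBDPS | O[C@H]1CC[C@]2(C)[C@H](CC=C(C)[C@H]2CC/C(C)=C/C(=O)O)[C@]1(C)CO[Si](c1ccccc1)(c1ccccc1)C(C)(C)C | intermediate
26 | 3-acetate, C15 acetic mixed anhydride | CC(=O)O[C@H]1CC[C@]2(C)[C@H](CC=C(C)[C@H]2CC/C(C)=C/C(=O)OC(C)=O)[C@]1(C)CO[Si](c1ccccc1)(c1ccccc1)C(C)(C)C | intermediate
27 | (13E)-3-acetoxy acid, 19-O-TBDPS | CC(=O)O[C@H]1CC[C@]2(C)[C@H](CC=C(C)[C@H]2CC/C(C)=C/C(=O)O)[C@]1(C)CO[Si](c1ccccc1)(c1ccccc1)C(C)(C)C | intermediate
28 | CNP0129162.1, ent-(13E)-3-acetoxy-19-hydroxylabda-7,13-dien-15-oic acid (3S,4R,5S,9R,10S) | CC(=O)O[C@H]1CC[C@]2(C)[C@H](CC=C(C)[C@H]2CC/C(C)=C/C(=O)O)[C@]1(C)CO | target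

Total step count: 16.
Longest linear sequence: 15 steps (steps 1–3 and 5–16, from 1). Step 4 runs in parallel.

Steps most likely to fail

Step 6.
- What may go wrong: the auxiliary may shield one face of the C4 radical incompletely. The dioxolane may also solvolyse slowly during the long oxidation in acetic acid.
- The fallback sets out from F7, made as in steps 4 and 5 from 8-phenylmenthol (whichever enantiomer gives the ent-labdane core of F2), and comes back at step 7 with F8 in place of 10. It replaces the oxidative cyclisation by a neutral group-transfer cyclisation that can be run cold.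
- Enolate selenenylation of F7 (NaH, THF, 0 °C; PhSeCl) would give the 2-(phenylselanyl) β-keto ester F1.
- Photolysis of its weak C–Se bond in toluene at low temperature starts a phenylselanyl group-transfer radical bicyclisation, which ends at the C8 tertiary selenide F2.
- H2O2–pyridine in CH2Cl2 at 0 °C, followed by selenoxide syn-elimination, gives F8. The share that eliminates towards C7 is already the 7-ene.

Step 7.
- What may go wrong: hydrogen may be abstracted at C9 instead of C7, with drift to the tetrasubstituted 8(9)-alkene, or the catalyst may stall.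
- The fallback sets out from 10 and comes back at 11. It fixes the alkene position by a sigmatropic event instead of an equilibration.
- SeO2/t-BuOOH allylic hydroxylation of the exocyclic alkene gives the axial 7-hydroxy-8(17)-ene F3.
- Myers reductive allylic transposition follows (2-nitrobenzenesulfonylhydrazide, PPh3, DEAD, THF, −30 → 23 °C). It displaces the C7 oxygen to give the allylic diazene F4.
- The retro-ene loss of nitrogen from F4 delivers hydrogen to C17 and places the double bond between C7 and C8 only.

Step 8.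
- What may go wrong: facial selectivity may be poor, because the equatorial trajectory at C3 is flanked by the bulky axial C4 ester and axial attack may compete.
- The fallback sets out from 11 and comes back at 13, which is hydrolysed to 14 as in step 9. It uses hydroxyl-directed hydride delivery instead of reagent bulk.
- The C3 ketone is masked in the flask as the lithium enolate F5 (LDA, THF, −78 °C).
- The ester is reduced with LiAlH4, and a neutral work-up gives the 3-oxo-19-ol F6.
- Saksena–Evans reduction with Me4NBH(OAc)3 in MeCN–AcOH at −30 °C binds boron to O19. It delivers hydride to C3 from the face that carries C19, which forces the C3–OH onto the opposite, axial side.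

Further compounds
F1 | step 6 | 8-phenylmenthyl 2-(phenylselanyl) derivative of F7 (hand of the auxiliary not drawn in F1, F2, F7 and F8) | CC([Se]c1ccccc1)(C(=O)CC/C(C)=C/CC/C(C)=C/CCC1(C)OCCO1)C(=O)OC1CC(C)CCC1C(C)(C)c1ccccc1
F2 | step 6 | 8-phenylmenthyl ent-13,13-ethylenedioxy-3-oxo-8-(phenylselanyl)-15,16-dinorlabdan-19-oate (C8 epimers) | O=C1CC[C@]2(C)[C@H](CCC(C)([Se]c3ccccc3)[C@H]2CCC2(C)OCCO2)[C@]1(C)C(=O)OC1CC(C)CCC1C(C)(C)c1ccccc1
F3 | step 7 | 7-hydroxy derivative of 10 (7-OH axial, on the face of H5 and H9) | O=C1CC[C@]2(C)[C@H](C[C@H](O)C(=C)[C@H]2CCC2(C)OCCO2)[C@]1(C)C(=O)O[C@H]1C[C@@H](C)CC[C@@H]1C(C)(C)c1ccccc1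
F4 | step 7 | C7 allylic diazene (inverted at C7) | O=C1CC[C@]2(C)[C@H](C[C@@H](N=N)C(=C)[C@H]2CCC2(C)OCCO2)[C@]1(C)C(=O)O[C@H]1C[C@@H](C)CC[C@@H]1C(C)(C)c1ccccc1
F5 | step 8 | C2–C3 lithium enolate of 11 | [Li]OC1=CC[C@]2(C)[C@H](CC=C(C)[C@H]2CCC2(C)OCCO2)[C@]1(C)C(=O)O[C@H]1C[C@@H](C)CC[C@@H]1C(C)(C)c1ccccc1
F6 | step 8 | ent-13,13-ethylenedioxy-19-hydroxy-15,16-dinorlabd-7-en-3-one | O=C1CC[C@]2(C)[C@H](CC=C(C)[C@H]2CCC2(C)OCCO2)[C@]1(C)CO
F7 | step 6 | 8-phenylmenthyl (6E,10E)-2,6,10-trimethyl-13-(2-methyl-1,3-dioxolan-2-yl)-3-oxotrideca-6,10-dienoate (from one enantiomer of the auxiliary) | CC(C(=O)CC/C(C)=C/CC/C(C)=C/CCC1(C)OCCO1)C(=O)OC1CC(C)CCC1C(C)(C)c1ccccc1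
F8 | step 6 | 8-phenylmenthyl ent-13,13-ethylenedioxy-3-oxo-15,16-dinorlabd-8(17)-en-19-oate (auxiliary as in F7) | O=C1CC[C@]2(C)[C@H](CCC(=C)[C@H]2CCC2(C)OCCO2)[C@]1(C)C(=O)OC1CC(C)CCC1C(C)(C)c1ccccc1
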